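A one-step world has one split of the solid substrate between its products, so I first asked whether north and east showed one, and they did not. East stayed flat, but north's target crept up from 47.6 % to 49.3 %; I still replaced each curve by its mean and checked that error below: north held 48.5 % target and 49.6 % side product B, east 68.6 % and 31.4 %. The ratio of target to side product B, a selectivity factor, read 0.977 in north and 2.18 in east.

the same everywhere: solid substrate 20 mM
- north: reagent 20 mM (fed, over 80 min); run made earlier
- east: reagent 80 mM (fed, over 80 min); run made earlier
- flask: reagent 40.0 mM (fed, over 80 min); time 3.0 d

| run | time / d | target / % | side product B / % |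
|---|---|---|---|
| north | 0.625 | 47.6 | 49.7 |
| north | 1.25 | 48.6 | 49.7 |
| north | 1.67 | 48.3 | 50.4 |
| north | 2.50 | 49.3 | 48.6 |
| east | 0.208 | 68.0 | 31.9 |
| east | 0.417 | 69.0 | 31.8 |
| east | 1.04 | 68.7 | 30.6 |
| east | 2.50 | 68.5 | 31.5 |

(standard deviation of a reading: 0.5 percentage points)

* amount of target at 3.0 d, in percent of the solid substrate charged
* amount of side product B at 3.0 d, in percent of the solid substrate charged

- in percentages every species weighs as the solid substrate in it: one side product B counts as two
- as a solid, counted per litre of solution: solid substrate
- what was read earlier has a scatter of 0.5 percentage points, one standard deviation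
- at the start none of the solid substrate is in solution

I assumed that the flask also stood on a plateau, and that its ratio rises with [reagent], but no faster than first order. Scaling north up then gave a ceiling of 1.95, or 66.1 % target, and scaling east down gave a floor of 1.09, or 52.1 %. To tighten this I replaced the curve between the runs by its mean slope: 0.579 is the split order, the rise in ln(ratio) per rise in ln[reagent]. It gave a ratio of 1.46, so 59.3 % target; north's last target reading in place of its mean, a north ratio of 0.994, gave 59.5 %.

The forecast gave 58 % target and 41.5 % side product B, reasoning “so the ratio scales roughly as reagent^0.6, weaker than first order”. That target lay inside my bracket, above its floor and below its ceiling, and 1.3 percentage points under my figure.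

    solid substrate ⇌ dissolved substrate, rate k1*(cs1 - [dissolved substrate]) while solid is left; crystals form when [dissolved substrate] > cs1 (solubility = 4.60 mM, k = 0.260 min⁻¹)
    dissolved substrate + reagent → target (k = 0.890 M⁻¹ min⁻¹)
    reagent → side product A (k = 7.10 × 10⁻⁴ min⁻¹)
    solid substrate + target → side product B (k = 1.70 M⁻¹ min⁻¹)

The flask gave 61.5 % target and 38.5 % side product B, a ratio of 1.60, so the forecast held. The split order read 0.710 below this flask, steeper than the 0.448 above it. Carried from east to a neighbour with 160 mM of reagent, 0.579 gave 76.5 % target, and that neighbour held 72.9 %. In this flask, side product B owed its existence to the low solubility of dissolved substrate: the run without that limit took side product B from 38.5 % to 0 %.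

(All runs stem from a simulated flask for substances that don't exist; noise was put on by code.)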